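- The vessel holds undissolved E and takes D by a steady feed over 2.5 d; the question is what stands in it when the feed ends.

| setting | Friday's | Wednesday's | north | south-west |
|---|---|---|---|---|
| D | 0.0050 M (fed, over 2.5 d) | 0.0075 M (fed, over 2.5 d) | 0.010 M (fed, over 2.5 d) | 0.010 M (fed, over 2.5 d) |
| E | 1.3 equiv | 1.3 equiv | 1.30 equiv | 1.30 equiv |
| temperature | 18 °C | 34 °C | 20 °C | 30 °C |
| remark | run made earlier; the fed solution adds 1.0 times the starting volume | run made earlier; the fed solution adds 1.0 times the starting volume | the fed solution adds 1.0 times the starting volume | the fed solution adds 1.0 times the starting volume |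
| time |  |  | 2.5 d | 2.5 d |

Friday's run (percent of the D charged)

| time / d | L / % | D / % | J / % |
|---|---|---|---|
| 0.500 | 7.7 | 12.2 | 0 |
| 1.04 | 24.3 | 16.7 | 0.7 |
| 1.67 | 45.3 | 18.2 | 3.8 |
| 2.08 | 58.9 | 18.2 | 5.8 |
| 2.50 | 73.9 | 18.5 | 7.8 |
| 3.00 | 83.5 | 6.4 | 9.5 |

Wednesday's run (percent of the D charged)

| time / h | L / % | D / % | J / % |
|---|---|---|---|
| 3.00 | 2.7 | 2.0 | 0 |
| 5.00 | 6.1 | 2.0 | 0.2 |
| 8.00 | 11.2 | 1.9 | 0.4 |
| 12.0 | 16.8 | 1.8 | 0.4 |
| 20.0 | 28.0 | 2.1 | 2.7 |
| 40.0 | 51.8 | 2.0 | 13.1 |

(standard deviation of a reading: 0.3 percentage points)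

- charges are per starting volume, the dose included; the dosed solution carries all of it
- given per volume of solution although it is solid: E
- on the list of suspects stand: E <-> Q; D -> L; 2 Q -> X; Q <-> G; Q + L -> J
- at the start none of E is in solution
- percentages count the whole charge, also what has not yet gone in

* which of these there is most of at the end, counted by the D in it, north (J / D / L)
* which of these there is most of at the end, counted by the D in it, south-west (J / D / L)
* the largest of these amounts at the end, in percent of the D charged, north
* the largest of these amounts at the end, in percent of the D charged, south-west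

- I write the balance of D, the smaller charge: the whole charge enters over the feed time t_f, and D leaves as L at k times what stands, with k the first-order rate constant.
- Where feed equals loss, D holds a steady state, and the readings show one. Friday's holds 18.2% at 2.08 d, which gives k = 2.20 d⁻¹. Wednesday's holds 2.0%, which gives 20.0 d⁻¹. Together they give an activation energy of 103 kJ mol⁻¹.
- Fastest rung: k comes to 2.93 d⁻¹ north and 11.8 d⁻¹ south-west. The half-lives of D are then 0.236 d and 0.0589 d, both shorter than the feed, so D follows the feed.
- I reckon (one minus exp(−k·t_f))/(k·t_f), which gives 13.6% north and 3.40% south-west. This is the standing share S, the part of the D charged that is still D when the feed ends.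
- Next rung: J starts late, reading 0% on Friday's at 0.500 d.
- Slowest rung: Wednesday's, at 34 °C, reads a half-life of L into J of 2.22 d. That is longer than the 1.25 d that L made during a steady feed has stood on average, so I expect L to lead in both flasks.
- L and J share 86.4% north and 96.6% south-west. Taking off Friday's J of 7.8% puts north L near 78.6%. South-west L lies lower, by an amount I can't reckon.
- The forecast names L north and L south-west, at 73% and 68%, with J near 13% and 28%: “L remains largest in both”. Its north figure is below mine.
- The flask gives L 74.8% north, with J 11.2% and D 14.0%, and L 73.9% south-west, with J 22.5% and D 3.62%.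

    E ⇌ Q, rate k1*(cs1 - [Q]) while solid is left; crystals form when [Q] > cs1 (solubility = 7.20 mM, k = 6.10 × 10⁻⁶ s⁻¹)
    D → L (k = 3.30 × 10⁻⁵ s⁻¹, Ea = 100 kJ mol⁻¹)
    2 Q → X (k = 0.00120 M⁻¹ s⁻¹, Ea = 64.0 kJ mol⁻¹)
    Q ⇌ G (K = 1.80, k = 6.20 × 10⁻⁶ s⁻¹, Ea = 109 kJ mol⁻¹, ΔH = −48.0 kJ mol⁻¹)
    Q + L → J (k = 7.50 × 10⁻⁴ M⁻¹ s⁻¹, Ea = 65.0 kJ mol⁻¹)
    (constants at 20 °C)

- South-west holds D at 3.62% against S of 3.40%. A repeat of south-west at 5 °C has k = 0.303 d⁻¹, so S comes to 70.1%, and that flask holds 69.4% of D. In south-west, D has a half-life of 0.063 d by making L at 2.50 d, while L has a half-life of 3.0 d by making J at 1.41 d. So in south-west the half-life of D is much shorter than that of L, and of the 96.4% of the D charged that is no longer D at the end, J holds 22.5% and L holds 73.9%.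

The readings come from a simulation from invented constants, and the scatter is random.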